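## Retrosynthetic overview

1. The quinone is made last by Teuber oxidation of a 21-hydroxy-20-amido arene (C18–H to C18=O); the benzene ring comes intact from 2-bromophenol.
2. The 19-membered lactam comes from an 18-membered aryl lactone (C1–O21) by C20–N coupling and O-to-N acyl shift, a one-atom ring expansion that forms N–C20 and N–C1.
3. The lactone comes from a seco acid by C1–O21 macrolactonisation; C3–C4 by Sonogashira coupling, the 4Z alkene by enyne semi-reduction.
4. The chain grows outward from the arene aldehyde: C14–C15 by Z-crotylboration with a pinene-derived borane, C11 by hydroformylation, C12–O by organocatalytic α-oxyamination, C10–C11 by Z-crotylboration with a tartrate boronate, C7–C9 by cross-metathesis with methacrolein, C6–C7 by allenylstannane addition.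
5. Ring order: arene (purchased), then 18-membered lactone, then 19-membered lactam, then quinone.

Assumption: locants C1–C21 follow the target's ansa numbering (C1 amide carbonyl, C15 carbinol carbon, C16–C21 ring carbons, N on C20, O on C21), TBS is tert-butyldimethylsilyl, and enantiopure but-3-yn-2-ol and (E)-3-iodo-2-methylacrylic acid are taken as catalogue compounds.

## Route

Step 1
Reactants: 1 2-bromophenol; 2 formaldehyde (used as paraformaldehyde)
Product: 3 3-bromo-2-hydroxybenzaldehyde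
Conditions: MgCl2, Et3N, (CH2O)n, THF, reflux; 1 M HCl work-up
Reagents that add atoms: none
Why: The magnesium phenoxide delivers formaldehyde to the only free ortho position and a second formaldehyde oxidises the benzylic alkoxide by hydride transfer (magnesium-mediated ortho-formylation), so only the 3-bromo salicylaldehyde forms.

Step 2
Reactants: 3 3-bromo-2-hydroxybenzaldehyde
Product: 4 3-bromo-2-(tert-butyldimethylsilyloxy)benzaldehyde
Conditions: TBSCl, imidazole, DMF, rt
Reagents that add atoms: tert-butyldimethylsilyl chloride, CC(C)(C)[Si](C)(C)Cl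
Why: Imidazole-promoted silylation of the acidic phenol masks it for the organometallic steps, and the flanking bromine and side chain later shield this aryl silyl ether from mild aqueous base.

Step 3
Reactants: 4 3-bromo-2-(tert-butyldimethylsilyloxy)benzaldehyde; 5 cis-2-butene
Product: 7 (1R,2S)-1-[3-bromo-2-(tert-butyldimethylsilyloxy)phenyl]-2-methylbut-3-en-1-ol, via Z-crotylbis(isopinocampheyl)borane 6 (not isolated)
Conditions: 5, KOtBu, n-BuLi, THF, −78 to −45 °C; (+)-Ipc2BOMe, −78 °C; BF3·OEt2; then 4, −78 °C; NaBO3·4H2O, THF/H2O, rt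
Reagents that add atoms: none
Why: Brown Z-crotylboration through a closed chair transition state gives the syn adduct, and the isopinocampheyl groups derived from (−)-α-pinene direct attack to the Re face of the aldehyde, setting 15R and 14S.

Step 4
Reactants: 7 (1R,2S)-1-[3-bromo-2-(tert-butyldimethylsilyloxy)phenyl]-2-methylbut-3-en-1-ol
Product: 8 tert-butyl{[(1R,2S)-1-[3-bromo-2-(tert-butyldimethylsilyloxy)phenyl]-2-methylbut-3-en-1-yl]oxy}dimethylsilane
Conditions: TBSOTf, 2,6-lutidine, CH2Cl2, −78 to 0 °C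
Reagents that add atoms: tert-butyldimethylsilyl triflate, CC(C)(C)[Si](C)(C)OS(=O)(=O)C(F)(F)F
Why: Silyl triflate silylation protects the hindered benzylic C15 alcohol so that it stays distinct from the hydroxyls to be methylated, and any aryl-to-alkyl silyl migration in step 3 would converge on the same bis-silyl ether.

Step 5
Reactants: 8 bis-TBS ether of 7; 9 carbon monoxide
Product: 10 (4S,5R)-5-[3-bromo-2-(tert-butyldimethylsilyloxy)phenyl]-5-(tert-butyldimethylsilyloxy)-4-methylpentanal
Conditions: CO/H2 (1:1, 10 bar), Rh(acac)(CO)2 (1 mol%), Xantphos (2 mol%), toluene, 70 °C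
Reagents that add atoms: none
Why: Linear-selective rhodium hydroformylation with a wide-bite-angle diphosphine adds C11 at the terminal carbon, the allylic methyl branch further disfavouring the branched aldehyde, and the aryl bromide is inert.

Step 6
Reactants: 10 C11 aldehyde
Product: 11 (2S,4S,5R)-5-[3-bromo-2-(tert-butyldimethylsilyloxy)phenyl]-5-(tert-butyldimethylsilyloxy)-4-methyl-2-[(2,2,6,6-tetramethylpiperidin-1-yl)oxy]pentanal
Conditions: TEMPO (1.3 equiv), CuCl2 (10 mol%), (5S)-5-benzyl-2,2,3-trimethylimidazolidin-4-one·CF3CO2H (20 mol%), air, acetone, 0 °C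
Reagents that add atoms: TEMPO, CC1(C)CCCC(C)(C)N1[O]
Why: Enamine-catalysed α-oxyamination, in which the benzyl group of the (5S)-imidazolidinone shields one face of the E-enamine so the copper-bound TEMPO adds to the open face, sets 12S and gives an isolable, configurationally stable α-aminooxy aldehyde.

Step 7
Reactants: 11 α-aminooxy aldehyde; 5 cis-2-butene
Product: 13 (3S,4R,5S,7S,8R)-8-[3-bromo-2-(tert-butyldimethylsilyloxy)phenyl]-8-(tert-butyldimethylsilyloxy)-3,7-dimethyl-5-[(2,2,6,6-tetramethylpiperidin-1-yl)oxy]oct-1-en-4-ol, via tartrate Z-crotylboronate 12 (not isolated)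
Conditions: 5, KOtBu, n-BuLi, THF, −78 to −25 °C; B(OiPr)3, −78 °C; 1 M HCl, Et2O, (S,S)-diisopropyl tartrate, MgSO4 (crude solution used directly); then 11, 4 Å MS, toluene, −78 °C; aq NaHCO3
Reagents that add atoms: none
Why: Roush Z-crotylboration through a closed chair transition state gives the 10,11-syn adduct, the (S,S)-tartrate ester directs the crotyl group to the Re face of the aldehyde (11R, 10S), and this is the matched case because Z-crotylboronates already add to α-alkoxy aldehydes with a strong Felkin–Anh/Cornforth preference for the 11,12-anti product; the boronate also needs no oxidative work-up, which spares the alkoxyamine.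

Step 8
Reactants: 13 aminooxy alcohol
Product: 14 (3S,4R,5S,7S,8R)-8-[3-bromo-2-(tert-butyldimethylsilyloxy)phenyl]-8-(tert-butyldimethylsilyloxy)-3,7-dimethyloct-1-ene-4,5-diol
Conditions: Zn dust, AcOH/THF/H2O (3:1:1), 50 °C
Reagents that add atoms: none
Why: Dissolving-metal reduction cleaves the weak N–O bond of the alkoxyamine to free the C12 hydroxyl without touching a stereocentre, the aryl bromide or the hindered silyl ethers.

Step 9
Reactants: 14 anti-diol
Product: 15 (3S,4R,5S,7S,8R)-8-[3-bromo-2-(tert-butyldimethylsilyloxy)phenyl]-8-(tert-butyldimethylsilyloxy)-4,5-dimethoxy-3,7-dimethyloct-1-ene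
Conditions: Me3OBF4, 1,8-bis(dimethylamino)naphthalene, 4 Å MS, CH2Cl2, rt
Reagents that add atoms: trimethyloxonium tetrafluoroborate, C[O+](C)C.F[B-](F)(F)F
Why: Meerwein-salt O-methylation under non-nucleophilic buffered conditions methylates both hydroxyls (C11 and C12) in one operation and avoids the alkoxide base that could strip the aryl silyl ether.

Step 10
Reactants: 15 dimethoxy alkene; 16 methacrolein
Product: 17 (2E,4S,5R,6S,8S,9R)-9-[3-bromo-2-(tert-butyldimethylsilyloxy)phenyl]-9-(tert-butyldimethylsilyloxy)-5,6-dimethoxy-2,4,8-trimethylnon-2-enal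
Conditions: 16 (10 equiv), second-generation Hoveyda–Grubbs catalyst (10 mol%), CH2Cl2, 40 °C
Reagents that add atoms: none
Why: Olefin cross-metathesis of the only terminal alkene with excess methacrolein gives the thermodynamically favoured E-trisubstituted enal, installing C7, C8 and the C8 methyl in one step.

Step 11
Reactants: 18 but-3-yn-2-ol
Product: 19 but-3-yn-2-yl methanesulfonate
Conditions: MsCl, Et3N, CH2Cl2, −78 to 0 °C
Reagents that add atoms: methanesulfonyl chloride, CS(=O)(=O)Cl
Why: O-Sulfonylation activates the propargylic alcohol with retention at carbon.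

Step 12
Reactants: 19 but-3-yn-2-yl methanesulfonate
Product: 20 tributyl(buta-1,2-dien-1-yl)stannane
Conditions: Bu3SnH, LDA, THF, −78 °C; CuBr·SMe2; then 19, −78 °C
Reagents that add atoms: tributyltin hydride, CCCC[SnH](CCCC)CCCC
Why: Anti SN2′ displacement of the propargylic mesylate by the stannylcopper reagent transfers the central chirality of 19 to the allene axis (Marshall allenylstannane synthesis).

Step 13
Reactants: 17 enal; 20 tributyl(buta-1,2-dien-1-yl)stannane
Product: 21 (3S,4R,5E,7S,8R,9S,11S,12R)-12-[3-bromo-2-(tert-butyldimethylsilyloxy)phenyl]-12-(tert-butyldimethylsilyloxy)-8,9-dimethoxy-3,5,7,11-tetramethyldodec-5-en-1-yn-4-ol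
Conditions: 20 (1.5 equiv, enantiomer chosen for the 6S centre), BF3·OEt2, CH2Cl2, −78 °C; aq NaHCO3
Reagents that add atoms: none
Why: BF3-promoted anti SE2′ addition of the allenylstannane through an open antiperiplanar transition state (Marshall propargylation) gives the syn homopropargylic alcohol, the allene axis fixing 6S and the syn topicity fixing 7R.

Step 14
Reactants: 21 homopropargylic alcohol
Product: 23 (3S,4R,5E,7S,8R,9S,11S,12R)-12-(3-bromo-2-hydroxyphenyl)-12-(tert-butyldimethylsilyloxy)-8,9-dimethoxy-3,5,7,11-tetramethyldodec-5-en-1-yn-4-yl carbamate, via N-trichloroacetyl carbamate 22 (not isolated)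
Conditions: Cl3CC(O)NCO, CH2Cl2, 0 °C; then K2CO3, MeOH, rt
Reagents that add atoms: trichloroacetyl isocyanate, O=C=NC(=O)C(Cl)(Cl)Cl
Why: Isocyanate acylation of the C7 alcohol followed by methanolysis removes the trichloroacetyl group and, in the same pot, the aryl silyl ether (phenoxide is a far better leaving group than the C15 alkoxide), giving the primary carbamate and the free phenol.

Step 15
Reactants: 23 alkyne carbamate; 24 (E)-3-iodo-2-methylacrylic acid
Product: 25 (2E,6S,7R,8E,10S,11R,12S,14S,15R)-15-(3-bromo-2-hydroxyphenyl)-7-(carbamoyloxy)-15-(tert-butyldimethylsilyloxy)-11,12-dimethoxy-2,6,8,10,14-pentamethylpentadeca-2,8-dien-4-ynoic acid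
Conditions: 24 (1.3 equiv), Pd(PPh3)2Cl2 (5 mol%), CuI (10 mol%), Et3N, THF, rt
Reagents that add atoms: none
Why: Sonogashira coupling forms C3–C4 with retention of the 2E geometry, the vinyl iodide reacting at room temperature while the aryl bromide stays untouched.

Step 16
Reactants: 25 enyne acid
Product: 26 (2E,4Z,6S,7R,8E,10S,11R,12S,14S,15R)-15-(3-bromo-2-hydroxyphenyl)-7-(carbamoyloxy)-15-(tert-butyldimethylsilyloxy)-11,12-dimethoxy-2,6,8,10,14-pentamethylpentadeca-2,4,8-trienoic acid
Conditions: Zn dust activated with Cu(OAc)2 and AgNO3, MeOH/H2O (1:1), 40 °C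
Reagents that add atoms: none
Why: Boland-type zinc reduction of the conjugated enyne delivers both hydrogens to one face of the alkyne to give the 4Z alkene without over-reduction or loss of the aryl bromide.

Step 17
Reactants: 26 seco acid
Product: 28 C1-to-O21 macrolactone of 26 (18-membered aryl ester; 20-bromo; 15-O-TBS; 7-O-carbamoyl), via mixed anhydride 27 (not isolated)
Conditions: 2-methyl-6-nitrobenzoic anhydride, DMAP, CH2Cl2 (1 mM), rt, slow addition of 26
Reagents that add atoms: none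
Why: Shiina macrolactonisation activates the acid as a mixed anhydride and acylpyridinium that the phenoxide captures under high dilution to close the 18-membered aryl ester, the primary carbamate being too weak a nucleophile to compete.

Step 18
Reactants: 28 18-membered aryl macrolactone
Product: 31 19-membered macrolactam phenol (N20–C1 amide; free 21-OH and 15-OH; 18-deoxy hydroquinone form of the target), via N-aryl ketimine lactone 29 (not isolated), via 20-amino lactone 30 (not isolated)
Conditions: Pd2(dba)3 (5 mol%), rac-BINAP (12 mol%), Ph2C=NH, Cs2CO3, toluene, 80 °C; then 48% aq HF, MeCN, 0 °C to rt; then aq NaHCO3 (pH 8), rt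
Reagents that add atoms: benzophenone imine, N=C(c1ccccc1)c1ccccc1
Why: Proposed new method: a one-flask aminative ring expansion in which zerovalent palladium with BINAP couples the aryl bromide with benzophenone imine (Buchwald–Hartwig amination with an ammonia surrogate), aqueous HF hydrolyses the ketimine and removes the C15 silyl ether, and on neutralisation the freed ortho-amino group attacks the neighbouring ester carbonyl through a five-membered tetrahedral intermediate that expels the phenoxide, so nitrogen is inserted and the ring grows from 18 to 19 atoms, driven by amide over aryl-ester stability; the closest known reactions are the O-to-N acyl shift of 2-aminophenyl esters and amine-triggered acyl-transfer ring expansions of lactams, neither shown for turning an aryl macrolactone into an ansa-lactam.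

Step 19
Reactants: 31 macrolactam phenol
Product: 32 target quinone (CNP0557283.1)
Conditions: (KO3S)2NO (Fremy's salt, 3 equiv), KH2PO4 buffer, acetone/H2O, rt
Reagents that add atoms: potassium nitrosodisulfonate, [O]N(S(=O)(=O)[O-])S(=O)(=O)[O-].[K+].[K+]
Why: Teuber oxidation takes the phenol to its phenoxyl radical, which a second nitrosodisulfonate traps at the only free position para to oxygen (C18), collapsing to the para-quinone because both ortho positions are blocked.

## Compound list

1 | 2-bromophenol | Oc1ccccc1Br | starting material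
2 | formaldehyde (used as paraformaldehyde) | C=O | starting material
3 | 3-bromo-2-hydroxybenzaldehyde | O=Cc1cccc(Br)c1O | intermediate
4 | 3-bromo-2-(tert-butyldimethylsilyloxy)benzaldehyde | O=Cc1cccc(Br)c1O[Si](C)(C)C(C)(C)C | intermediate
5 | cis-2-butene | C/C=C\C | starting material
6 | (Z)-but-2-en-1-ylbis[(1S,2R,3S,5S)-2,6,6-trimethylbicyclo[3.1.1]heptan-3-yl]borane | C/C=C\CB([C@H]1C[C@H]2C[C@@H]([C@@H]1C)C2(C)C)[C@H]1C[C@H]2C[C@@H]([C@@H]1C)C2(C)C | intermediate
7 | (1R,2S)-1-[3-bromo-2-(TBS-oxy)phenyl]-2-methylbut-3-en-1-ol | CC(C)(C)[Si](C)(C)Oc1c(Br)cccc1[C@H](O)[C@@H](C)C=C | intermediate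
8 | bis-TBS ether of 7 | CC(C)(C)[Si](C)(C)Oc1c(Br)cccc1[C@H](O[Si](C)(C)C(C)(C)C)[C@@H](C)C=C | intermediate
9 | carbon monoxide | [C-]#[O+] | starting material
10 | (4S,5R)-5-[3-bromo-2-(TBS-oxy)phenyl]-5-(TBS-oxy)-4-methylpentanal | CC(C)(C)[Si](C)(C)Oc1c(Br)cccc1[C@H](O[Si](C)(C)C(C)(C)C)[C@@H](C)CCC=O | intermediate
11 | (2S,4S,5R)-2-[(2,2,6,6-tetramethylpiperidin-1-yl)oxy] derivative of 10 | CC(C)(C)[Si](C)(C)Oc1c(Br)cccc1[C@H](O[Si](C)(C)C(C)(C)C)[C@@H](C)C[C@H](ON1C(C)(C)CCCC1(C)C)C=O | intermediate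
12 | diisopropyl (4S,5S)-2-[(Z)-but-2-en-1-yl]-1,3,2-dioxaborolane-4,5-dicarboxylate | C/C=C\CB1O[C@H](C(=O)OC(C)C)[C@@H](C(=O)OC(C)C)O1 | intermediate
13 | (3S,4R,5S,7S,8R)-8-aryl-8-(TBS-oxy)-3,7-dimethyl-5-[(2,2,6,6-tetramethylpiperidin-1-yl)oxy]oct-1-en-4-ol (aryl = 3-bromo-2-(TBS-oxy)phenyl) | CC(C)(C)[Si](C)(C)Oc1c(Br)cccc1[C@H](O[Si](C)(C)C(C)(C)C)[C@@H](C)C[C@H](ON1C(C)(C)CCCC1(C)C)[C@H](O)[C@@H](C)C=C | intermediate
14 | (3S,4R,5S,7S,8R)-8-aryl-8-(TBS-oxy)-3,7-dimethyloct-1-ene-4,5-diol | CC(C)(C)[Si](C)(C)Oc1c(Br)cccc1[C@H](O[Si](C)(C)C(C)(C)C)[C@@H](C)C[C@H](O)[C@H](O)[C@@H](C)C=C | intermediate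
15 | (3S,4R,5S,7S,8R)-8-aryl-8-(TBS-oxy)-4,5-dimethoxy-3,7-dimethyloct-1-ene | CC(C)(C)[Si](C)(C)Oc1c(Br)cccc1[C@H](O[Si](C)(C)C(C)(C)C)[C@@H](C)C[C@H](OC)[C@H](OC)[C@@H](C)C=C | intermediate
16 | methacrolein | CC(=C)C=O | starting material
17 | (2E,4S,5R,6S,8S,9R)-9-aryl-9-(TBS-oxy)-5,6-dimethoxy-2,4,8-trimethylnon-2-enal | CC(C)(C)[Si](C)(C)Oc1c(Br)cccc1[C@H](O[Si](C)(C)C(C)(C)C)[C@@H](C)C[C@H](OC)[C@H](OC)[C@@H](C)/C=C(C)/C=O | intermediate
18 | but-3-yn-2-ol (one enantiomer; the structures do not show the hand of 18–20) | CC(O)C#C | starting material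
19 | but-3-yn-2-yl methanesulfonate | CC(OS(C)(=O)=O)C#C | intermediate
20 | tributyl(buta-1,2-dien-1-yl)stannane | CCCC[Sn](CCCC)(CCCC)C([H])=C=C([H])C | intermediate
21 | (3S,4R,5E,7S,8R,9S,11S,12R)-12-aryl-12-(TBS-oxy)-8,9-dimethoxy-3,5,7,11-tetramethyldodec-5-en-1-yn-4-ol | CC(C)(C)[Si](C)(C)Oc1c(Br)cccc1[C@H](O[Si](C)(C)C(C)(C)C)[C@@H](C)C[C@H](OC)[C@H](OC)[C@@H](C)/C=C(C)/[C@H](O)[C@@H](C)C#C | intermediate
22 | N-trichloroacetyl carbamate of 21 | CC(C)(C)[Si](C)(C)Oc1c(Br)cccc1[C@H](O[Si](C)(C)C(C)(C)C)[C@@H](C)C[C@H](OC)[C@H](OC)[C@@H](C)/C=C(C)/[C@H](OC(=O)NC(=O)C(Cl)(Cl)Cl)[C@@H](C)C#C | intermediate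
23 | C7 carbamate with free 21-phenol and 15-O-TBS (terminal alkyne) | Oc1c(Br)cccc1[C@H](O[Si](C)(C)C(C)(C)C)[C@@H](C)C[C@H](OC)[C@H](OC)[C@@H](C)/C=C(C)/[C@H](OC(N)=O)[C@@H](C)C#C | intermediate
24 | (E)-3-iodo-2-methylacrylic acid | OC(=O)/C(C)=C/I | starting material
25 | (2E,6S,7R,8E,10S,11R,12S,14S,15R)-en-4-ynoic seco acid | Oc1c(Br)cccc1[C@H](O[Si](C)(C)C(C)(C)C)[C@@H](C)C[C@H](OC)[C@H](OC)[C@@H](C)/C=C(C)/[C@H](OC(N)=O)[C@@H](C)C#C/C=C(\C)C(=O)O | intermediate
26 | (2E,4Z,6S,7R,8E,10S,11R,12S,14S,15R)-trienoic seco acid | Oc1c(Br)cccc1[C@H](O[Si](C)(C)C(C)(C)C)[C@@H](C)C[C@H](OC)[C@H](OC)[C@@H](C)/C=C(C)/[C@H](OC(N)=O)[C@@H](C)/C=C\C=C(/C)C(=O)O | intermediate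
27 | mixed anhydride of 26 with 2-methyl-6-nitrobenzoic acid | Oc1c(Br)cccc1[C@H](O[Si](C)(C)C(C)(C)C)[C@@H](C)C[C@H](OC)[C@H](OC)[C@@H](C)/C=C(C)/[C@H](OC(N)=O)[C@@H](C)/C=C\C=C(/C)C(=O)OC(=O)c1c(C)cccc1[N+](=O)[O-] | intermediate
28 | 18-membered aryl macrolactone (C1 on O21; 20-bromo; 15-O-TBS; 7-O-carbamoyl) | O=C1Oc2c(Br)cccc2[C@H](O[Si](C)(C)C(C)(C)C)[C@@H](C)C[C@H](OC)[C@H](OC)[C@@H](C)/C=C(C)/[C@H](OC(N)=O)[C@@H](C)/C=C\C=C1/C | intermediate
29 | 20-(diphenylmethylene)amino analogue of 28 | O=C1Oc2c(N=C(c3ccccc3)c3ccccc3)cccc2[C@H](O[Si](C)(C)C(C)(C)C)[C@@H](C)C[C@H](OC)[C@H](OC)[C@@H](C)/C=C(C)/[C@H](OC(N)=O)[C@@H](C)/C=C\C=C1/C | intermediate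
30 | 20-amino-15-hydroxy aryl macrolactone | O=C1Oc2c(N)cccc2[C@H](O)[C@@H](C)C[C@H](OC)[C@H](OC)[C@@H](C)/C=C(C)/[C@H](OC(N)=O)[C@@H](C)/C=C\C=C1/C | intermediate
31 | 19-membered macrolactam phenol (21-OH, 15-OH, 18-H) | O=C1Nc2cccc(c2O)[C@H](O)[C@@H](C)C[C@H](OC)[C@H](OC)[C@@H](C)/C=C(C)/[C@H](OC(N)=O)[C@@H](C)/C=C\C=C1/C | intermediate
32 | CNP0557283.1 (6S,7R,10S,11R,12S,14S,15R; 2E,4Z,8E) | CO[C@H]1[C@@H](OC)C[C@H](C)[C@@H](O)C2=CC(=O)C=C(NC(=O)/C(C)=C/C=C\[C@H](C)[C@@H](OC(N)=O)/C(C)=C/[C@@H]1C)C2=O | target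

## Step count and risks

Total step count: 19. Longest linear sequence: 17 steps (steps 1–10 and 13–19, from 2-bromophenol); the allenylstannane arm (steps 11–12) adds two.

The three steps most likely to fail:

Step 18 (the proposed ring expansion). The risks are ionisation of the allylic C7 carbamate by zerovalent palladium, N-arylation of the primary carbamate, and loss of the aryl ester before the amine is unmasked. The fallback uses only known chemistry and closes the lactam directly; it sets out from 21 and comes back at 31. Acid 24 is converted through its isobutyl mixed anhydride (isobutyl chloroformate, N-methylmorpholine, then NH3) into (E)-3-iodo-2-methylacrylamide F5. Sonogashira coupling of 21 with F5 (Pd(PPh3)2Cl2, CuI, Et3N) gives the enyne amide F6, and zinc reduction as in step 16 gives the (2E,4Z)-dienamide F7. Intramolecular N-arylation of the primary amide by the aryl bromide (CuI, N,N′-dimethylethylenediamine, K2CO3, toluene, 100 °C, 2 mM), the established ansamycin macrolactam closure, gives the bis-silylated macrolactam F8. Trichloroacetyl isocyanate followed by K2CO3/MeOH installs the C7 carbamate and frees the phenol to give the carbamate phenol F9, and HF·pyridine removes the C15 silyl ether to give 31.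

Step 17 (macrolactonisation). The nucleophile is a 2,6-disubstituted phenol and the activated (2E,4Z)-dienoic acid may isomerise or oligomerise. The fallback forms the ester intermolecularly and closes the ring by C–C coupling; it sets out from 23 and comes back at 28. Acid 24 with oxalyl chloride gives (E)-3-iodo-2-methylacryloyl chloride F2. Acylation of the phenol of 23 (Et3N, catalytic DMAP, CH2Cl2, 0 °C) gives the aryl iodoacrylate F3. Intramolecular Sonogashira coupling (Pd(PPh3)4, CuI, iPr2NEt, THF, 1 mM, slow addition) gives the 18-membered enyne lactone F4, and zinc reduction as in step 16 gives 28.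

Step 10 (cross-metathesis). The alkene is allylically branched and methacrolein is a sluggish partner, so conversion may stall or the catalyst may decompose. The fallback replaces metathesis by cleavage and olefination; it sets out from 15 and comes back at 17. Oxidative cleavage of the terminal alkene (OsO4 catalytic, NaIO4, 2,6-lutidine, dioxane/H2O) gives the α-methyl C9 aldehyde F1, which is used at once in a Wittig reaction with 2-(triphenylphosphoranylidene)propanal (toluene, 90 °C) to give the E-enal 17.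

Further compounds

F1 | step 10 | (2R,3R,4S,6S,7R)-7-[3-bromo-2-(TBS-oxy)phenyl]-7-(TBS-oxy)-3,4-dimethoxy-2,6-dimethylheptanal | CC(C)(C)[Si](C)(C)Oc1c(Br)cccc1[C@H](O[Si](C)(C)C(C)(C)C)[C@@H](C)C[C@H](OC)[C@H](OC)[C@@H](C)C=O
F2 | step 17 | (E)-3-iodo-2-methylacryloyl chloride | ClC(=O)/C(C)=C/I
F3 | step 17 | 21-O-[(E)-3-iodo-2-methylacryloyl] ester of 23 | I/C=C(\C)C(=O)Oc1c(Br)cccc1[C@H](O[Si](C)(C)C(C)(C)C)[C@@H](C)C[C@H](OC)[C@H](OC)[C@@H](C)/C=C(C)/[C@H](OC(N)=O)[C@@H](C)C#C
F4 | step 17 | 18-membered 2E-en-4-yne aryl macrolactone | O=C1Oc2c(Br)cccc2[C@H](O[Si](C)(C)C(C)(C)C)[C@@H](C)C[C@H](OC)[C@H](OC)[C@@H](C)/C=C(C)/[C@H](OC(N)=O)[C@@H](C)C#C/C=C1\C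
F5 | step 18 | (E)-3-iodo-2-methylacrylamide | NC(=O)/C(C)=C/I
F6 | step 18 | enyne primary amide from 21 (7-OH; aryl O-TBS; 15-O-TBS) | CC(C)(C)[Si](C)(C)Oc1c(Br)cccc1[C@H](O[Si](C)(C)C(C)(C)C)[C@@H](C)C[C@H](OC)[C@H](OC)[C@@H](C)/C=C(C)/[C@H](O)[C@@H](C)C#C/C=C(\C)C(N)=O
F7 | step 18 | (2E,4Z)-dienamide (7-OH; aryl O-TBS; 15-O-TBS) | CC(C)(C)[Si](C)(C)Oc1c(Br)cccc1[C@H](O[Si](C)(C)C(C)(C)C)[C@@H](C)C[C@H](OC)[C@H](OC)[C@@H](C)/C=C(C)/[C@H](O)[C@@H](C)/C=C\C=C(/C)C(N)=O
F8 | step 18 | 19-membered macrolactam (7-OH; 21-O-TBS; 15-O-TBS) | O=C1Nc2cccc(c2O[Si](C)(C)C(C)(C)C)[C@H](O[Si](C)(C)C(C)(C)C)[C@@H](C)C[C@H](OC)[C@H](OC)[C@@H](C)/C=C(C)/[C@H](O)[C@@H](C)/C=C\C=C1/C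
F9 | step 18 | 19-membered macrolactam (7-O-carbamoyl; 21-OH; 15-O-TBS) | O=C1Nc2cccc(c2O)[C@H](O[Si](C)(C)C(C)(C)C)[C@@H](C)C[C@H](OC)[C@H](OC)[C@@H](C)/C=C(C)/[C@H](OC(N)=O)[C@@H](C)/C=C\C=C1/C
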